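**Plan**

1. Numbering used: ring C1 (C=O), C2 (pentenyl), C3 (ester chain), C4 (OH), C5 (Br); chain carbons C1′–C8′ run outward from C3 (C8′ is the ester carbon).
2. Retrosynthesis: cut C5–Br (enol-ether bromination); cut C2–C3 of the cyclopentenone, which unravels to a 2,5-disubstituted furylcarbinol (Piancatelli retron); cut the two carbinol C–C bonds (C2–CH2 of the pentenyl group, then C1–C2); open the furan to a methyl ynone; last cut C5′–C6′, with reconnection of C5′ to C3.
3. Enabling feature: in the furan and ynone precursors C3 is at the carbonyl oxidation level, and C3 plus C1′–C5′ are six contiguous carbons, so they are carried as the ring of cyclohexanone. An alkoxy radical on C3 opens this temporary six-membered ring, leaves C3 as the ynone carbonyl and releases C5′ as a primary radical that methyl acrylate (C6′–C8′) captures.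
4. Forward order: cyclohexanone plus propynyl Grignard; ring-opening/Giese step (whole ester chain in place); furan ring from the ynone; C2 by formylation; pentynyl addition; semihydrogenation; cyclopentenone ring by Piancatelli rearrangement and isomerisation; resolution; silylation; bromination; desilylation.
5. Stereochemistry: the Z-alkene comes from Lindlar semihydrogenation. C4 comes from lipase kinetic resolution of the racemic hydroxy enone (the 4S alcohol is kept; its descriptor becomes 4R once Br sits on C5, the centre itself is not touched). C5 comes from bromination anti to the C4 silyloxy group (trans, 5S).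

Key step: step 2

Remark: racemic compounds 12, 13 and 15 are written without a descriptor at the carbinol carbon; 14 is drawn as one enantiomer of the racemic trans isomer.

**Step 1**
Reactants: 1 cyclohexanone; 2 1-propynylmagnesium bromide
Product: 3 1-(prop-1-yn-1-yl)cyclohexan-1-ol
Conditions: THF, 0 °C to rt; aq. NH4Cl
Reagents that add atoms: none
Why: 1,2-addition of an alkynyl Grignard reagent to a ketone; no stereocentre is formed.

**Step 2**
Reactants: 3 1-(prop-1-yn-1-yl)cyclohexan-1-ol; 4 methyl acrylate
Product: 5 methyl 9-oxododec-10-ynoate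
Conditions: [Ir(dF(CF3)ppy)2(5,5′-d(CF3)bpy)]PF6 (2 mol %), Bu4N[O2P(OBu)2] (20 mol %), 4 (3 equiv), PhCF3, blue LEDs, rt, degassed
Reagents that add atoms: none
Why: Proposed new method: the excited Ir(III) complex and the phosphate base remove the O–H hydrogen of 3 by proton-coupled electron transfer; the tertiary alkoxy radical on C3 undergoes β-scission of a ring C–C bond to give the conjugated ynone carbonyl and the primary C5′ radical, which adds to the β-carbon of methyl acrylate (polarity-matched Giese addition) to form C5′–C6′, and the α-ester radical is reduced by Ir(II) and protonated by the phosphoric acid, so the cycle is redox- and proton-neutral. The closest known reaction type is the photocatalytic alkoxy-radical ring opening and Giese alkylation of 1-alkyl- and 1-aryl-cycloalkanols; a 1-alkynyl carbinol has not been used in it. No ring is closed (the temporary six-membered ring is opened) and no stereocentre is formed. The step needs regioselective scission, which the substrate secures because the only exocyclic β-bond leads to an sp carbon (an alkynyl radical is not accessible), while ring cleavage is driven by formation of the conjugated ynone. It also needs capture of the nucleophilic primary radical by the acrylate before it adds to the product ynone, which the excess of the unhindered terminal acceptor over the β-methyl-substituted ynone should secure.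

**Step 3**
Reactants: 5 methyl 9-oxododec-10-ynoate
Product: 7 methyl 8-(furan-2-yl)octanoate, via allenyl ketone 6 (not isolated)
Conditions: CuI (10 mol %), Et3N–DMA (1:7), 110 °C
Reagents that add atoms: none
Why: Copper(I)-catalysed cycloisomerisation of an alkynyl ketone to a furan: triethylamine shifts the methyl ynone to the allenyl ketone 6, whose carbonyl oxygen closes onto the allene terminus (5-endo) and aromatises, so the ketone carbon becomes the furan carbon that carries the chain; no stereocentre.

**Step 4**
Reactants: 7 methyl 8-(furan-2-yl)octanoate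
Product: 9 methyl 8-(5-formylfuran-2-yl)octanoate, via iminium chloride 8 (not isolated)
Conditions: POCl3 (1.2 equiv), DMF, 0 °C to 40 °C; then H2O, 0 °C to rt
Reagents that add atoms: N,N-dimethylformamide CN(C)C=O (formyl carbon); water O (aldehyde oxygen)
Why: Vilsmeier–Haack formylation, which takes place at the free α-position of a 2-alkylfuran and leaves the ester untouched; no stereocentre.

**Step 5**
Reactants: 9 methyl 8-(5-formylfuran-2-yl)octanoate; 10 1-bromopent-2-yne
Product: 12 methyl 8-[5-(1-hydroxyhex-3-yn-1-yl)furan-2-yl]octanoate (racemic), via allenylzinc bromide 11 (not isolated)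
Conditions: Zn dust (activated), THF, 0 °C to rt; aq. NH4Cl
Reagents that add atoms: none
Why: Barbier-type zinc propargylation: the allenylzinc form adds to the aldehyde through an SE2′ transition state to give the homopropargylic alcohol, the organozinc does not attack the methyl ester, and the new carbinol centre is left racemic because it is lost in step 7.

**Step 6**
Reactants: 12 methyl 8-[5-(1-hydroxyhex-3-yn-1-yl)furan-2-yl]octanoate
Product: 13 methyl 8-{5-[(3Z)-1-hydroxyhex-3-en-1-yl]furan-2-yl}octanoate (racemic)
Conditions: H2 (1 atm), Lindlar catalyst, quinoline, EtOAc, rt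
Reagents that add atoms: none
Why: Lindlar semihydrogenation: syn addition of H2 on the poisoned Pd surface gives the Z-alkene and stops there; furan and ester are not reduced.

**Step 7**
Reactants: 13 methyl 8-{5-[(3Z)-1-hydroxyhex-3-en-1-yl]furan-2-yl}octanoate
Product: 15 methyl 8-[5-hydroxy-3-oxo-2-[(2Z)-pent-2-en-1-yl]cyclopent-1-en-1-yl]octanoate (racemic), via trans-hydroxycyclopentenone 14 (not isolated)
Conditions: dioxane–H2O (1:1), NaOAc/AcOH buffer (pH 5), 95 °C; then aq. NaHCO3/Na2CO3 to pH 8.5, 50 °C
Reagents that add atoms: water O
Why: Piancatelli rearrangement (ionisation of the furylcarbinol, water attack at the chain-bearing furan carbon, ring opening and conrotatory 4π closure to trans-14) followed by base-mediated isomerisation (conjugate addition of water, E1cB loss of the tertiary hydroxyl) to the more stable tetrasubstituted enone, the established way to rethrolone-type 4-hydroxy-3-alkyl-2-alkenylcyclopentenones; C4 is formed racemic.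

**Step 8**
Reactants: 15 methyl 8-[5-hydroxy-3-oxo-2-[(2Z)-pent-2-en-1-yl]cyclopent-1-en-1-yl]octanoate (racemic)
Product: 16 methyl 8-[(5S)-5-hydroxy-3-oxo-2-[(2Z)-pent-2-en-1-yl]cyclopent-1-en-1-yl]octanoate
Conditions: lipase PS (Burkholderia cepacia), vinyl acetate, MTBE, 30 °C, stopped a little past half conversion; chromatography
Reagents that add atoms: none
Why: Lipase-catalysed kinetic resolution by irreversible transesterification: by the usual preference of lipases for secondary alcohols, and as known for the closely related rethrolones, the 4R alcohol (large group = substituted C3 side) is acetylated, and the wanted 4S alcohol stays unreacted and is separated.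

**Step 9**
Reactants: 16 methyl 8-[(5S)-5-hydroxy-3-oxo-2-[(2Z)-pent-2-en-1-yl]cyclopent-1-en-1-yl]octanoate
Product: 17 methyl 8-[(5S)-5-[(tert-butyldimethylsilyl)oxy]-3-oxo-2-[(2Z)-pent-2-en-1-yl]cyclopent-1-en-1-yl]octanoate
Conditions: TBSCl, imidazole, DMF, rt
Reagents that add atoms: tert-butyldimethylsilyl chloride CC(C)(C)[Si](C)(C)Cl
Why: Silyl ether formation protects the alcohol against the base of step 10 and supplies the bulky group that directs the bromination; the stereocentre is not touched.

**Step 10**
Reactants: 17 methyl 8-[(5S)-5-[(tert-butyldimethylsilyl)oxy]-3-oxo-2-[(2Z)-pent-2-en-1-yl]cyclopent-1-en-1-yl]octanoate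
Product: 19 methyl 8-[(4S,5R)-4-bromo-5-[(tert-butyldimethylsilyl)oxy]-3-oxo-2-[(2Z)-pent-2-en-1-yl]cyclopent-1-en-1-yl]octanoate, via silyl dienol ether 18 (not isolated)
Conditions: LiHMDS (1.1 equiv), TMSCl (1.3 equiv), THF, −78 °C; then NBS (1.05 equiv), −78 °C to −40 °C, dark
Reagents that add atoms: N-bromosuccinimide O=C1CCC(=O)N1Br
Why: Kinetic α′-deprotonation at C5 with in situ silylation gives the cross-conjugated silyl dienol ether 18, which NBS brominates at C5 (α-bromination of a silyl enol ether) on the face anti to the neighbouring OTBS group, setting the trans (5S) bromide; the enol ether reacts far faster than the Z-alkene.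

**Step 11**
Reactants: 19 methyl 8-[(4S,5R)-4-bromo-5-[(tert-butyldimethylsilyl)oxy]-3-oxo-2-[(2Z)-pent-2-en-1-yl]cyclopent-1-en-1-yl]octanoate
Product: 20 methyl 8-[(4S,5R)-4-bromo-5-hydroxy-3-oxo-2-[(2Z)-pent-2-en-1-yl]cyclopent-1-en-1-yl]octanoate (the target; (4R,5S)-5-bromo-4-hydroxy in cyclopentenone numbering)
Conditions: 48% aq. HF, MeCN, 0 °C
Reagents that add atoms: none
Why: Acidic fluoride desilylation removes the TBS group without base, so the α-bromo-β-hydroxy ketone does not close to an epoxide or eliminate, and neither stereocentre is touched.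

**Compound list**

1 | cyclohexanone | O=C1CCCCC1 | starting material
2 | 1-propynylmagnesium bromide | CC#C[Mg]Br | starting material
3 | 1-(prop-1-yn-1-yl)cyclohexan-1-ol | CC#CC1(O)CCCCC1 | intermediate
4 | methyl acrylate | C=CC(=O)OC | starting material
5 | methyl 9-oxododec-10-ynoate | CC#CC(=O)CCCCCCCC(=O)OC | intermediate
6 | methyl 9-oxododeca-10,11-dienoate (allenyl ketone, not isolated) | C=C=CC(=O)CCCCCCCC(=O)OC | intermediate
7 | methyl 8-(furan-2-yl)octanoate | COC(=O)CCCCCCCc1ccco1 | intermediate
8 | {[5-(8-methoxy-8-oxooctyl)furan-2-yl]methylidene}dimethyliminium chloride (not isolated) | C[N+](C)=Cc1ccc(CCCCCCCC(=O)OC)o1.[Cl-] | intermediate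
9 | methyl 8-(5-formylfuran-2-yl)octanoate | COC(=O)CCCCCCCc1ccc(C=O)o1 | intermediate
10 | 1-bromopent-2-yne | CCC#CCBr | starting material
11 | (penta-1,2-dien-3-yl)zinc bromide, the allenyl form of pent-2-ynylzinc bromide (not isolated) | C=C=C(CC)[Zn]Br | intermediate
12 | methyl 8-[5-(1-hydroxyhex-3-yn-1-yl)furan-2-yl]octanoate (racemic) | CCC#CCC(O)c1ccc(CCCCCCCC(=O)OC)o1 | intermediate
13 | methyl 8-{5-[(3Z)-1-hydroxyhex-3-en-1-yl]furan-2-yl}octanoate (racemic) | CC/C=C\CC(O)c1ccc(CCCCCCCC(=O)OC)o1 | intermediate
14 | methyl 8-[(1R*,5S*)-1-hydroxy-4-oxo-5-[(2Z)-pent-2-en-1-yl]cyclopent-2-en-1-yl]octanoate (racemic, OH and pentenyl trans; not isolated) | O=C1C=C[C@](O)(CCCCCCCC(=O)OC)[C@@H]1C/C=C\CC | intermediate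
15 | methyl 8-[5-hydroxy-3-oxo-2-[(2Z)-pent-2-en-1-yl]cyclopent-1-en-1-yl]octanoate (racemic) | CC/C=C\CC1=C(CCCCCCCC(=O)OC)C(O)CC1=O | intermediate
16 | methyl 8-[(5S)-5-hydroxy-3-oxo-2-[(2Z)-pent-2-en-1-yl]cyclopent-1-en-1-yl]octanoate | CC/C=C\CC1=C(CCCCCCCC(=O)OC)[C@@H](O)CC1=O | intermediate
17 | methyl 8-[(5S)-5-[(tert-butyldimethylsilyl)oxy]-3-oxo-2-[(2Z)-pent-2-en-1-yl]cyclopent-1-en-1-yl]octanoate | CC/C=C\CC1=C(CCCCCCCC(=O)OC)[C@@H](O[Si](C)(C)C(C)(C)C)CC1=O | intermediate
18 | methyl 8-[(5S)-5-[(tert-butyldimethylsilyl)oxy]-2-[(2Z)-pent-2-en-1-yl]-3-(trimethylsilyloxy)cyclopenta-1,3-dien-1-yl]octanoate (not isolated) | CC/C=C\CC1=C(CCCCCCCC(=O)OC)[C@@H](O[Si](C)(C)C(C)(C)C)C=C1O[Si](C)(C)C | intermediate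
19 | methyl 8-[(4S,5R)-4-bromo-5-[(tert-butyldimethylsilyl)oxy]-3-oxo-2-[(2Z)-pent-2-en-1-yl]cyclopent-1-en-1-yl]octanoate | CC/C=C\CC1=C(CCCCCCCC(=O)OC)[C@@H](O[Si](C)(C)C(C)(C)C)[C@H](Br)C1=O | intermediate
20 | methyl 8-[(4S,5R)-4-bromo-5-hydroxy-3-oxo-2-[(2Z)-pent-2-en-1-yl]cyclopent-1-en-1-yl]octanoate | CC/C=C\CC1=C(CCCCCCCC(=O)OC)[C@@H](O)[C@H](Br)C1=O | target

**Totals and risks**

Total step count: 11. Longest linear sequence: 11 steps (1 to 20; compounds 2, 4 and 10 are bought).

Steps most likely to fail:

Step 2 (proposed new method). β-Scission of the unstrained six-membered alkoxy radical may be too slow against back hydrogen transfer, or the ring-opened radical may be lost to addition to the ynone product and to telomerisation of the acrylate. The fallback uses known chemistry, sets out from methyl acrylate 4 and comes back at furan ester 7. Furan is lithiated (n-BuLi, THF, 0 °C) and alkylated with 1-bromo-5-chloropentane to 2-(5-chloropentyl)furan F1. Finkelstein exchange (NaI, acetone, reflux) gives 2-(5-iodopentyl)furan F2. The primary radical made from F2 by iodine abstraction ((Me3Si)3SiH, AIBN, toluene, 80 °C) adds to 4 in a Giese reaction and gives 7. The same C5′–C6′ bond is thus formed from a halide instead of from a ring, and step 3 is not needed.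

Step 3. Amine-induced oligomerisation of the ynone (conjugate addition, self-condensation through the α′-methylene) may outrun the propargyl–allenyl shift. The fallback sets out from cyclohexanone 1 and comes back at 7; the furan is formed by cyclodehydration of a cis-γ-hydroxy enone instead of by isomerisation. The lithium acetylide of tert-butyldimethyl(prop-2-yn-1-yloxy)silane is added to 1 to give 1-[3-(tert-butyldimethylsilyloxy)prop-1-yn-1-yl]cyclohexan-1-ol F3. The conditions of step 2 with 4 should give methyl 12-(tert-butyldimethylsilyloxy)-9-oxododec-10-ynoate F4. Lindlar semihydrogenation gives methyl (10Z)-12-(tert-butyldimethylsilyloxy)-9-oxododec-10-enoate F5. TsOH in wet THF removes the silyl group, and the cis-hydroxy enone closes and loses water to give 7.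

Step 10. The C5 enolate may expel the β-silyloxy group (E1cB) before it is silylated, the product may be brominated twice, or the facial selectivity may be low. The fallback sets out from alcohol 16 and comes back at target 20. The protecting group and the enolate are given up, and 16 is brominated through its enol under acid with pyrrolidone hydrotribromide (THF, rt), a reagent that prefers ketone α-positions to C=C bonds. The α-bromo ketone can equilibrate through the enol to the trans isomer, so the selectivity comes from thermodynamic instead of kinetic control. No new compound is made (F0).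

**Further compounds**

F1 | step 2 | 2-(5-chloropentyl)furan | ClCCCCCc1ccco1
F2 | step 2 | 2-(5-iodopentyl)furan | ICCCCCc1ccco1
F3 | step 3 | 1-[3-(tert-butyldimethylsilyloxy)prop-1-yn-1-yl]cyclohexan-1-ol | CC(C)(C)[Si](C)(C)OCC#CC1(O)CCCCC1
F4 | step 3 | methyl 12-[(tert-butyldimethylsilyl)oxy]-9-oxododec-10-ynoate | CC(C)(C)[Si](C)(C)OCC#CC(=O)CCCCCCCC(=O)OC
F5 | step 3 | methyl (10Z)-12-[(tert-butyldimethylsilyl)oxy]-9-oxododec-10-enoate | CC(C)(C)[Si](C)(C)OC/C=C\C(=O)CCCCCCCC(=O)OC
F0 | step 10 | none | none
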